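The data were computed for an exercise; the scatter is artificial.

Slowness in this flask can be clocked like a first-order lag.

all flasks: solid substrate 0.12 M; gas phase 58 mM (held)

|  | remark | time |
|---|---|---|
| dawn | the very flask that is asked about, followed so far |  |
| flask |  | 12 min |
- dawn (time / min: target / %, starting material / %): 0.417: 0.2, 10.5; 0.667: 0.8, 15.0; 1.33: 0.2, 23.6; 2.50: 6.4, 33.1; 5.00: 21.6, 38.9

(scatter of a reading: 1 percentage point)
- in percentages every species weighs as the solid substrate in it: one side product counts as two
- as a solid, counted per litre of solution: solid substrate
- at the start none of the gas is dissolved
- the numbers in the tables scatter by 1 percentage point (one standard deviation)
- on the list of suspects stand: gas phase <-> dissolved gas; solid substrate <-> starting material; starting material + dissolved gas -> target; starting material + target -> side product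
- at the start none of the solid substrate is in solution
- starting material means what is dissolved; the solid is not counted in it
- the target in the flask at 12 min, as a percentage of the solid substrate charged
- the starting material in the flask at 12 min, as a percentage of the solid substrate charged
- the side product in the flask at 12 min, as a percentage of the solid substrate charged

You want the lag of starting material turning into target, and the last two dawn readings show it, past the target's early delay. Take the numbers in turn. The target rises 15 percentage points between them, and a point of scatter at either end shows strongly in that rise. The mean starting material, 36.0%, is larger than the rise, so the same point moves the result less.

Dividing the rise by that level and by the time between gives 0.169 min⁻¹. This is the conversion constant, the target gained per minute per unit of starting material in solution. It is a pseudo-first-order reading that assumes steady dissolved gas, and it means a half-life of 4.10 min.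

Now go round twice. Holding starting material at 38.9% for the remaining 7.00 min gives 67.6% of the charge converted. By this estimate 32.4% remains as starting material at the end, so the mean falls, and my second round gives 63.8%, with no split between target and side product.

The forecast does split it: 62% target, 28% starting material, 6% side product, noting “The side product is unobserved”.

The flask gives 49.1% target, 18.5% starting material and 32.4% side product.

    gas phase ⇌ dissolved gas, rate k1*(csat - [dissolved gas]) (kL = 0.0140 s⁻¹)
    solid substrate ⇌ starting material, rate k2*(cs2 - [starting material]) while solid is left; crystals form when [starting material] > cs2 (solubility = 0.0770 M, k = 0.00630 s⁻¹)
    starting material + dissolved gas → target (k = 0.0590 M⁻¹ s⁻¹)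
    starting material + target → side product (k = 0.0220 M⁻¹ s⁻¹)

At 3.67 min the target step uses starting material 8.1 times as fast as the side step. Carried to the neighbour read at 8.0 min, the constant gives 14 points of target made since 6.00 min. That neighbour shows 14 points, the target's rise plus half of the side product's rise.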